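**Plan**

Eudesmane numbering is used: ring A = C1–C5 and C10, ring B = C5–C10, C11 = carbinol carbon on C7, C14 = methyl on C10, C15 = methyl on C4.
Retrosynthesis: the chlorohydrin ester is cut to a 3α,4α-diol and a (2S,3R)-epoxy acid (HCl opens the epoxide last), and the diol goes back to a C3=C4 alkene. Ring B is then cut at C8–C9 and C6=C7 at once, into ring A bromo aldehyde 14 and the two-carbon ynol ether 18. C5–C6 is cut by a [2,3]-Wittig retron and ring A by a Diels–Alder retron.
Forward: ring A by Diels–Alder reaction, C6 onto C5 by [2,3] shift, ring B by nickel-mediated splicing of C7–C8 between C9 and C6, then diol, ester, chlorohydrin.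
Enabling feature: C9 is a CH2 on the quaternary C10, so its bromide is inert through the route and its alkylnickel has no β-hydrogen. It lies 1,4 to the aldehyde carbon C6 on C5, and the ring B enone C8(=O)–C7=C6 is the hydrolysed form of the 3-ethoxy allylic alcohol that an ynol ether C7≡C8–OEt delivers.
Stereochemistry: C10 from the catalyst in the Diels–Alder step; C5 from CBS reduction at C3 and suprafacial [2,3] transfer; C3 and C4 from OsO4 on the α-face, opposite the axial C14 methyl; C2′ and C3′ from Sharpless epoxidation and SN2 opening by chloride.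

Key step: step 10

Assumption: the sense of induction of the TADDOL catalyst in step 1 is set by the choice of its antipode; the antipode that gives the (S)-enone 5 is used.

**Step 1**
Reactants: 1 (E)-3-(tert-butyldimethylsilyloxy)-N,N-dimethylbuta-1,3-dien-1-amine; 2 methacrolein
Product: 5 (S)-4-(hydroxymethyl)-4-methylcyclohex-2-en-1-one, via Diels–Alder adduct 3 (not isolated), via amino alcohol 4 (not isolated)
Conditions: 1-naphthyl-TADDOL (20 mol %), toluene, −80 °C; LiAlH4, Et2O, −78 °C → rt; HF (aq.), MeCN, rt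
Reagents that add atoms: none
Why: The hydrogen-bond-catalysed Diels–Alder reaction of a 1-amino-3-silyloxy diene with an α-substituted acrolein is a known reaction type in which the chiral diol activates the aldehyde and shields one face, so the quaternary centre (later C10) is set by the catalyst, the amino terminus fixes the regiochemistry, and hydride reduction followed by HF-induced loss of dimethylamine and the silyl group should unveil the 4,4-disubstituted enone.

**Step 2**
Reactants: 5 (S)-4-(hydroxymethyl)-4-methylcyclohex-2-en-1-one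
Product: 6 (S)-4-(bromomethyl)-4-methylcyclohex-2-en-1-one
Conditions: Ph3PBr2 (from PPh3 and Br2), imidazole, DMF, 0 → 60 °C
Reagents that add atoms: bromine, BrBr
Why: Appel-type bromination through the alkoxyphosphonium salt converts neopentyl-type primary alcohols to bromides by SN2 without skeletal rearrangement, and neither the enone nor the stereocentre is touched.

**Step 3**
Reactants: 6 (S)-4-(bromomethyl)-4-methylcyclohex-2-en-1-one
Product: 7 (S)-4-(bromomethyl)-2-iodo-4-methylcyclohex-2-en-1-one
Conditions: I2, pyridine, CH2Cl2, 0 °C → rt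
Reagents that add atoms: iodine, II
Why: α-Iodination of an enone with I2/pyridine (addition of pyridine at the β-carbon, iodination of the enolate, elimination) is well precedented for 4,4-disubstituted cyclohexenones and places the halogen on the later C4.

**Step 4**
Reactants: 7 (S)-4-(bromomethyl)-2-iodo-4-methylcyclohex-2-en-1-one
Product: 8 (S)-4-(bromomethyl)-2,4-dimethylcyclohex-2-en-1-one
Conditions: Me4Sn, Pd2(dba)3 (2.5 mol %), AsPh3, CuI, NMP, 60 °C
Reagents that add atoms: tetramethylstannane, C[Sn](C)(C)C
Why: Stille coupling of a 2-iodoenone with Me4Sn is a standard route to 2-methyl enones, and the alkyl C–Br bond on the quaternary carbon should not undergo oxidative addition to zerovalent palladium under these conditions.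

**Step 5**
Reactants: 8 (S)-4-(bromomethyl)-2,4-dimethylcyclohex-2-en-1-one
Product: 9 (1S,4S)-4-(bromomethyl)-2,4-dimethylcyclohex-2-en-1-ol
Conditions: (R)-Me-CBS oxazaborolidine (20 mol %), BH3·SMe2, THF, −20 °C; MeOH
Reagents that add atoms: none
Why: CBS reduction of a 2-substituted cyclohexenone, in which the substituted alkene arm acts as the large group, is reagent-controlled and with the (R)-catalyst should give the (1S)-alcohol, that is the C3 hydroxyl cis to the C14 methyl and trans to CH2Br.

**Step 6**
Reactants: 9 (1S,4S)-4-(bromomethyl)-2,4-dimethylcyclohex-2-en-1-ol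
Product: 11 tributyl({[(1S,4S)-4-(bromomethyl)-2,4-dimethylcyclohex-2-en-1-yl]oxy}methyl)stannane, via potassium alkoxide 10 (not isolated)
Conditions: KH, THF, 0 °C; Bu3SnCH2I, 18-crown-6, rt
Reagents that add atoms: tributyl(iodomethyl)stannane, CCCC[Sn](CCCC)(CCCC)CI
Why: O-Alkylation of the potassium alkoxide with tributyl(iodomethyl)stannane is the standard entry to a Wittig–Still precursor, and the trans-disposed neopentyl bromide cannot be reached by the alkoxide.

**Step 7**
Reactants: 11 tributyl({[(1S,4S)-4-(bromomethyl)-2,4-dimethylcyclohex-2-en-1-yl]oxy}methyl)stannane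
Product: 13 [(1S,6S)-6-(bromomethyl)-2,6-dimethylcyclohex-2-en-1-yl]methanol, via lithiomethyl ether 12 (not isolated)
Conditions: n-BuLi, THF, −78 → −40 °C; H2O
Reagents that add atoms: none
Why: Tin–lithium exchange gives an α-alkoxymethyllithium that undergoes the [2,3]-sigmatropic Wittig–Still rearrangement suprafacially, so the new C5–C6 bond forms on the face that carried the C3 oxygen (cis to C14, trans to CH2Br) and the C3=C4 alkene is created, while exchange at tin should be much faster than any attack on the hindered C–Br bond at −78 °C.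

**Step 8**
Reactants: 13 [(1S,6S)-6-(bromomethyl)-2,6-dimethylcyclohex-2-en-1-yl]methanol
Product: 14 (1S,6S)-6-(bromomethyl)-2,6-dimethylcyclohex-2-ene-1-carbaldehyde
Conditions: Dess–Martin periodinane, NaHCO3, CH2Cl2, 0 °C
Reagents that add atoms: none
Why: Buffered Dess–Martin oxidation of a primary alcohol is near-neutral, so neither epimerisation at C5 nor migration of the β,γ-double bond into conjugation is expected.

**Step 9**
Reactants: 15 ethoxyacetylene
Product: 18 triethyl[(4-ethoxy-2-methylbut-3-yn-2-yl)oxy]silane, via lithium ethoxyacetylide 16 (not isolated), via lithium alkoxide 17 (not isolated)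
Conditions: n-BuLi, THF, −78 °C; acetone; Et3SiCl, −78 °C → rt
Reagents that add atoms: acetone, CC(C)=O; chlorotriethylsilane, CC[Si](Cl)(CC)CC
Why: Addition of lithium ethoxyacetylide to acetone and in-situ silylation of the tertiary alkoxide is a standard preparation of a protected ynol ether, and the silyl group blocks Meyer–Schuster rearrangement.

**Step 10**
Reactants: 14 (1S,6S)-6-(bromomethyl)-2,6-dimethylcyclohex-2-ene-1-carbaldehyde; 18 triethyl[(4-ethoxy-2-methylbut-3-yn-2-yl)oxy]silane
Product: 20 11-(triethylsilyloxy)eudesma-3,6-dien-8-one, via hydroxy enol ether 19 (not isolated)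
Conditions: NiBr2(dme) (10 mol %), 4,4′-di-tert-butyl-2,2′-bipyridine (10 mol %), Zn (3 equiv), NaI (0.5 equiv), MeCN/THF, 40 °C; then 1 M HCl, THF, 0 °C
Reagents that add atoms: water, O
Why: Proposed new method: zerovalent nickel (from NiBr2(dme) and Zn) takes up the neopentyl C9–Br bond of 14 to give a divalent alkylnickel bromide that has no β-hydrogen, this adds syn across ynol ether 18 with the alkyl group going to the ethoxy-bearing carbon (C8) and nickel to C7, the alkenylnickel adds to the C6 aldehyde, zinc reduces the nickel alkoxide to turn the catalyst over, and acid work-up of the 3-ethoxy allylic alcohol 19 gives the enone by loss of the C6 hydroxyl, addition of water at C8 and loss of ethanol. The closest known reaction types are the nickel-catalysed alkylative coupling of an alkyne, an aldehyde and an organozinc, and the NiBr2(dppe)/Zn annulation of ortho-halobenzaldehydes with alkynes to indenols; new here are the sp3 halide partner and the ynol ether. Ring B closes by 6-exo-trig attack of the C7 alkenylnickel on the aldehyde carbonyl, with the C7=C8 bond endocyclic. The only new stereocentre, the C6 carbinol of 19, is not controlled and is erased in the hydrolysis, while C5 and C10 are untouched. The step needs regioselective insertion (C9 to C8), which the polarisation of the ynol ether and the bulk of the C11 group at C7 both favour; chemoselective activation of C–Br beside the aldehyde, which the mild reductant and the absence of β-hydrogens allow; and ionisation at C6 instead of C11, which the silyl ether on the C11 oxygen should secure.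

**Step 11**
Reactants: 20 11-(triethylsilyloxy)eudesma-3,6-dien-8-one
Product: 21 3α,4α-dihydroxy-11-(triethylsilyloxy)eudesm-6-en-8-one
Conditions: OsO4 (2 mol %), NMO, acetone/H2O, 0 °C → rt
Reagents that add atoms: N-methylmorpholine N-oxide, C[N+]1([O-])CCOCC1; water, O
Why: Upjohn dihydroxylation takes the electron-rich trisubstituted C3=C4 alkene in preference to the enone, and osmium should approach the α-face of the trans-fused decalin, away from the axial C14 methyl, to give the 3α,4α-cis-diol.

**Step 12**
Reactants: 22 (E)-2-methylbut-2-en-1-ol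
Product: 23 [(2R,3R)-2,3-dimethyloxiran-2-yl]methanol
Conditions: Ti(OiPr)4 (10 mol %), D-(−)-diisopropyl tartrate (12 mol %), t-BuOOH, 4 Å MS, CH2Cl2, −20 °C
Reagents that add atoms: tert-butyl hydroperoxide, CC(C)(C)OO
Why: Sharpless asymmetric epoxidation of a trisubstituted (E)-allylic alcohol is highly enantioselective, and since the L-(+)-tartrate gives (2S,3S)-epoxy alcohols from (E)-allylic alcohols, the D-(−)-tartrate should give the (2R,3R)-isomer.

**Step 13**
Reactants: 23 [(2R,3R)-2,3-dimethyloxiran-2-yl]methanol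
Product: 24 (2S,3R)-2,3-dimethyloxirane-2-carboxylic acid
Conditions: TEMPO (10 mol %), PhI(OAc)2, MeCN/H2O, rt
Reagents that add atoms: water, O
Why: TEMPO/PhI(OAc)2 oxidation in aqueous acetonitrile takes a primary alcohol to the acid through the aldehyde hydrate without opening the epoxide, and the descriptor at C2 changes to S only through the change in priorities.

**Step 14**
Reactants: 21 3α,4α-dihydroxy-11-(triethylsilyloxy)eudesm-6-en-8-one; 24 (2S,3R)-2,3-dimethyloxirane-2-carboxylic acid
Product: 26 3α-[(2S,3R)-2,3-epoxy-2-methylbutanoyloxy]-4α-hydroxy-11-(triethylsilyloxy)eudesm-6-en-8-one, via mixed anhydride 25 (not isolated)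
Conditions: 24, 2,4,6-trichlorobenzoyl chloride, Et3N, THF, rt; then 21, DMAP, toluene, 50 °C
Reagents that add atoms: none
Why: Yamaguchi esterification through the mixed anhydride should acylate the secondary C3 hydroxyl in preference to the tertiary C4 hydroxyl and the silylated C11 oxygen, and the compact epoxy acid is a feasible partner for the hindered axial alcohol.

**Step 15**
Reactants: 26 3α-[(2S,3R)-2,3-epoxy-2-methylbutanoyloxy]-4α-hydroxy-11-(triethylsilyloxy)eudesm-6-en-8-one
Product: 27 3α-[(2R,3S)-3-chloro-2-hydroxy-2-methylbutanoyloxy]-4α-hydroxy-11-(triethylsilyloxy)eudesm-6-en-8-one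
Conditions: HCl (1 M in Et2O), CH2Cl2, −20 → 0 °C
Reagents that add atoms: hydrogen chloride, Cl
Why: Acid-mediated opening of a 2,3-epoxy ester by chloride occurs at C3′ by SN2 with inversion, since attack at the quaternary carbon next to the carbonyl is disfavoured sterically and electronically, which should give the (2′R,3′S)-chlorohydrin.

**Step 16**
Reactants: 27 3α-[(2R,3S)-3-chloro-2-hydroxy-2-methylbutanoyloxy]-4α-hydroxy-11-(triethylsilyloxy)eudesm-6-en-8-one
Product: 28 3α-[(2R,3S)-3-chloro-2-hydroxy-2-methylbutanoyloxy]-4α,11-dihydroxyeudesm-6-en-8-one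
Conditions: HF·pyridine, pyridine, THF, 0 °C → rt
Reagents that add atoms: none
Why: Cleavage of the tertiary triethylsilyl ether with buffered HF·pyridine is base-free, so the chlorohydrin should not re-close to the epoxide, and the tertiary alcohols and the enone are left intact.

**Compound list**

1 | (E)-3-(tert-butyldimethylsilyloxy)-N,N-dimethylbuta-1,3-dien-1-amine | CN(C)/C=C/C(=C)O[Si](C)(C)C(C)(C)C | starting material
2 | methacrolein | CC(=C)C=O | starting material
3 | (1S,2R)-4-(tert-butyldimethylsilyloxy)-2-(dimethylamino)-1-methylcyclohex-3-ene-1-carbaldehyde (endo adduct, formed in the flask) | O=C[C@@]1(C)CCC(O[Si](C)(C)C(C)(C)C)=C[C@H]1N(C)C | intermediate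
4 | [(1S,2R)-4-(tert-butyldimethylsilyloxy)-2-(dimethylamino)-1-methylcyclohex-3-en-1-yl]methanol (formed in the flask) | OC[C@@]1(C)CCC(O[Si](C)(C)C(C)(C)C)=C[C@H]1N(C)C | intermediate
5 | (S)-4-(hydroxymethyl)-4-methylcyclohex-2-en-1-one | O=C1CC[C@](C)(CO)C=C1 | intermediate
6 | (S)-4-(bromomethyl)-4-methylcyclohex-2-en-1-one | O=C1CC[C@](C)(CBr)C=C1 | intermediate
7 | (S)-4-(bromomethyl)-2-iodo-4-methylcyclohex-2-en-1-one | O=C1CC[C@](C)(CBr)C=C1I | intermediate
8 | (S)-4-(bromomethyl)-2,4-dimethylcyclohex-2-en-1-one | O=C1CC[C@](C)(CBr)C=C1C | intermediate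
9 | (1S,4S)-4-(bromomethyl)-2,4-dimethylcyclohex-2-en-1-ol | O[C@H]1CC[C@](C)(CBr)C=C1C | intermediate
10 | potassium (1S,4S)-4-(bromomethyl)-2,4-dimethylcyclohex-2-en-1-olate (formed in the flask) | [K]O[C@H]1CC[C@](C)(CBr)C=C1C | intermediate
11 | tributyl({[(1S,4S)-4-(bromomethyl)-2,4-dimethylcyclohex-2-en-1-yl]oxy}methyl)stannane | CCCC[Sn](CCCC)(CCCC)CO[C@H]1CC[C@](C)(CBr)C=C1C | intermediate
12 | ({[(1S,4S)-4-(bromomethyl)-2,4-dimethylcyclohex-2-en-1-yl]oxy}methyl)lithium (formed in the flask) | [Li]CO[C@H]1CC[C@](C)(CBr)C=C1C | intermediate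
13 | [(1S,6S)-6-(bromomethyl)-2,6-dimethylcyclohex-2-en-1-yl]methanol | OC[C@H]1C(C)=CCC[C@]1(C)CBr | intermediate
14 | (1S,6S)-6-(bromomethyl)-2,6-dimethylcyclohex-2-ene-1-carbaldehyde | O=C[C@H]1C(C)=CCC[C@]1(C)CBr | intermediate
15 | ethoxyacetylene | CCOC#C | starting material
16 | lithium ethoxyacetylide (formed in the flask) | CCOC#C[Li] | intermediate
17 | lithium 4-ethoxy-2-methylbut-3-yn-2-olate (formed in the flask) | CCOC#CC(C)(C)O[Li] | intermediate
18 | triethyl[(4-ethoxy-2-methylbut-3-yn-2-yl)oxy]silane | CCOC#CC(C)(C)O[Si](CC)(CC)CC | intermediate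
19 | 8-ethoxy-11-(triethylsilyloxy)eudesma-3,7-dien-6-ol (formed in the flask as its zinc alkoxide, C6 configuration not controlled) | CC1=CCC[C@]2(C)CC(OCC)=C(C(C)(C)O[Si](CC)(CC)CC)C(O)[C@@H]12 | intermediate
20 | 11-(triethylsilyloxy)eudesma-3,6-dien-8-one; (4aR,8aR)-5,8a-dimethyl-3-[2-(triethylsilyloxy)propan-2-yl]-4a,7,8,8a-tetrahydronaphthalen-2(1H)-one | CC1=CCC[C@]2(C)CC(=O)C(C(C)(C)O[Si](CC)(CC)CC)=C[C@@H]12 | intermediate
21 | 3α,4α-dihydroxy-11-(triethylsilyloxy)eudesm-6-en-8-one; (4aR,5S,6R,8aR)-5,6-dihydroxy-5,8a-dimethyl-3-[2-(triethylsilyloxy)propan-2-yl]-4a,5,6,7,8,8a-hexahydronaphthalen-2(1H)-one | O[C@@H]1CC[C@]2(C)CC(=O)C(C(C)(C)O[Si](CC)(CC)CC)=C[C@H]2[C@]1(C)O | intermediate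
22 | (E)-2-methylbut-2-en-1-ol | C/C=C(\C)CO | starting material
23 | [(2R,3R)-2,3-dimethyloxiran-2-yl]methanol | C[C@H]1O[C@]1(C)CO | intermediate
24 | (2S,3R)-2,3-dimethyloxirane-2-carboxylic acid | C[C@H]1O[C@]1(C)C(O)=O | intermediate
25 | (2S,3R)-2,3-dimethyloxirane-2-carboxylic 2,4,6-trichlorobenzoic anhydride (formed in the flask) | C[C@H]1O[C@]1(C)C(=O)OC(=O)c2c(Cl)cc(Cl)cc2Cl | intermediate
26 | 3α-[(2S,3R)-2,3-epoxy-2-methylbutanoyloxy]-4α-hydroxy-11-(triethylsilyloxy)eudesm-6-en-8-one | C[C@H]3O[C@]3(C)C(=O)O[C@@H]1CC[C@]2(C)CC(=O)C(C(C)(C)O[Si](CC)(CC)CC)=C[C@H]2[C@]1(C)O | intermediate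
27 | 3α-[(2R,3S)-3-chloro-2-hydroxy-2-methylbutanoyloxy]-4α-hydroxy-11-(triethylsilyloxy)eudesm-6-en-8-one | C[C@H](Cl)[C@](C)(O)C(=O)O[C@@H]1CC[C@]2(C)CC(=O)C(C(C)(C)O[Si](CC)(CC)CC)=C[C@H]2[C@]1(C)O | intermediate
28 | 3α-[(2R,3S)-3-chloro-2-hydroxy-2-methylbutanoyloxy]-4α,11-dihydroxyeudesm-6-en-8-one (3R,4S,5R,10R) | C[C@H](Cl)[C@](C)(O)C(=O)O[C@@H]1CC[C@]2(C)CC(=O)C(C(C)(C)O)=C[C@H]2[C@]1(C)O | target

**Step count**

Total: 16 steps. Longest linear sequence: 13 steps (steps 1–8, 10, 11, 14, 15, 16).

**Steps most likely to fail**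

Step 10 (proposed new method). The alkylnickel may be protonated or homocoupled before it inserts into the ynol ether. Zinc halide may promote carbonyl–alkyne metathesis between the aldehyde and the ynol ether. The aldehyde may epimerise at C5, and in the acid work-up the allyl cation may lose the C5 proton instead of taking up water.
Fallback, from aldehyde 14 back to enone 20, by known reactions: commercial ethyl 3-hydroxy-3-methylbutanoate is silylated (Et3SiOTf, 2,6-lutidine) to ethyl 3-methyl-3-(triethylsilyloxy)butanoate F1. Its lithium enolate F2 (LDA, THF, −78 °C) is added to 14 to give the β-hydroxy ester F3, which forms the C6–C7 bond by aldol addition. SmI2 (THF/HMPA, or with catalytic NiI2) should then close ring B by intramolecular nucleophilic acyl substitution of the C9 bromide on the ester, forming the C8–C9 bond and giving the β-hydroxy ketone F4. Mesylation to the mesylate F5 (MsCl, Et3N) and elimination (DBU) should give 20.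

Step 7. The [2,3] shift has to form a bond at a carbon next to the quaternary centre on its more hindered face. A competing [1,2] shift, simple protonation of the organolithium, or bromine–lithium exchange may take over.
Fallback, from enone 8 back to alcohol 13: reduction of 8 with the (S)-Me-CBS catalyst gives the C3-epimeric alcohol (1R,4S)-4-(bromomethyl)-2,4-dimethylcyclohex-2-en-1-ol F6. Acylation with picolinoyl chloride hydrochloride (Et3N, DMAP) gives the picolinate F7. Copper-catalysed anti-SN2′ substitution with (isopropoxydimethylsilyl)methylmagnesium chloride (CuBr·SMe2, THF, −40 °C) places the carbon on C5 on the face opposite the leaving group and gives the silane F8. Tamao oxidation (H2O2, KF, KHCO3, THF/MeOH) then gives 13.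

Step 15. The late epoxide opening may lose regio- or chemoselectivity: chloride or adventitious water may attack the wrong carbon, the tertiary C4 alcohol may dehydrate under acid, or the silyl ether may be lost early.
Fallback, from epoxy acid 24 (coupled with diol 21) back to target 28: the epoxide is opened on the small acid, where the outcome can be checked and purified, to give (2R,3S)-3-chloro-2-hydroxy-2-methylbutanoic acid F9 (HCl, Et2O). Bis-silylation (Et3SiOTf, 2,6-lutidine) gives the silyl ester silyl ether F10, and mild methanolysis of the silyl ester (K2CO3, MeOH/H2O, then dilute acid) gives (2R,3S)-3-chloro-2-methyl-2-(triethylsilyloxy)butanoic acid F11. Yamaguchi activation to the mixed anhydride F12 and coupling with 21 (DMAP, toluene, 60 °C) gives the bis(triethylsilyl) ether F13, and HF·pyridine removes both silyl groups to give 28.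

**Further compounds**

F1 | step 10 | ethyl 3-methyl-3-(triethylsilyloxy)butanoate | CCOC(=O)CC(C)(C)O[Si](CC)(CC)CC
F2 | step 10 | lithium enolate of ethyl 3-methyl-3-(triethylsilyloxy)butanoate | CCOC(O[Li])=CC(C)(C)O[Si](CC)(CC)CC
F3 | step 10 | ethyl 2-{[(1S,6S)-6-(bromomethyl)-2,6-dimethylcyclohex-2-en-1-yl](hydroxy)methyl}-3-methyl-3-(triethylsilyloxy)butanoate | CCOC(=O)C(C(O)[C@H]1C(C)=CCC[C@]1(C)CBr)C(C)(C)O[Si](CC)(CC)CC
F4 | step 10 | 6-hydroxy-11-(triethylsilyloxy)eudesm-3-en-8-one | CC1=CCC[C@]2(C)CC(=O)C(C(C)(C)O[Si](CC)(CC)CC)C(O)[C@@H]12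
F5 | step 10 | 6-(methanesulfonyloxy)-11-(triethylsilyloxy)eudesm-3-en-8-one | CC1=CCC[C@]2(C)CC(=O)C(C(C)(C)O[Si](CC)(CC)CC)C(OS(C)(=O)=O)[C@@H]12
F6 | step 7 | (1R,4S)-4-(bromomethyl)-2,4-dimethylcyclohex-2-en-1-ol | O[C@@H]1CC[C@](C)(CBr)C=C1C
F7 | step 7 | (1R,4S)-4-(bromomethyl)-2,4-dimethylcyclohex-2-en-1-yl pyridine-2-carboxylate | O=C(O[C@@H]1CC[C@](C)(CBr)C=C1C)c1ccccn1
F8 | step 7 | {[(1S,6S)-6-(bromomethyl)-2,6-dimethylcyclohex-2-en-1-yl]methyl}(isopropoxy)dimethylsilane | CC(C)O[Si](C)(C)C[C@H]1C(C)=CCC[C@]1(C)CBr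
F9 | step 15 | (2R,3S)-3-chloro-2-hydroxy-2-methylbutanoic acid | C[C@H](Cl)[C@](C)(O)C(O)=O
F10 | step 15 | triethylsilyl (2R,3S)-3-chloro-2-methyl-2-(triethylsilyloxy)butanoate | C[C@H](Cl)[C@](C)(O[Si](CC)(CC)CC)C(=O)O[Si](CC)(CC)CC
F11 | step 15 | (2R,3S)-3-chloro-2-methyl-2-(triethylsilyloxy)butanoic acid | C[C@H](Cl)[C@](C)(O[Si](CC)(CC)CC)C(O)=O
F12 | step 15 | (2R,3S)-3-chloro-2-methyl-2-(triethylsilyloxy)butanoic 2,4,6-trichlorobenzoic anhydride | C[C@H](Cl)[C@](C)(O[Si](CC)(CC)CC)C(=O)OC(=O)c1c(Cl)cc(Cl)cc1Cl
F13 | step 15 | 3α-[(2R,3S)-3-chloro-2-methyl-2-(triethylsilyloxy)butanoyloxy]-4α-hydroxy-11-(triethylsilyloxy)eudesm-6-en-8-one | C[C@H](Cl)[C@](C)(O[Si](CC)(CC)CC)C(=O)O[C@@H]1CC[C@]2(C)CC(=O)C(C(C)(C)O[Si](CC)(CC)CC)=C[C@H]2[C@]1(C)O
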